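Ring A is taken back to a non-aromatic masked ortho-benzoquinone. The plan rests on the vicinal oxygen pair C7–O/C7a–O1 of ring A (benzofuran numbering). Oxidation of the C7 phenol of an isovanillin-derived cinnamaldehyde makes C7a electrophilic. An enantiopure allylic alcohol (C2 already R) adds there as O1. Its tethered vinylboronate then closes C3 onto C3a by an intramolecular Diels–Alder reaction in the same flask. The precursors are a simple phenol and a chiral alcohol; the product is a bicyclo[2.2.2]octenone. Oxidation of the C–B bond triggers retro-aldol cleavage of the one surplus C–C bond and loss of methanol, which restores ring A; C3 settles trans. Reduction and O-methylation finish.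

Key step: step 5

Remark: the labels O1, C2, C3, C3a, C4 to C7 and C7a are the benzofuran positions of the target and are kept for the same atoms in all earlier compounds. Ring A is the benzo ring and Bpin is the 4,4,5,5-tetramethyl-1,3,2-dioxaborolan-2-yl group.
Assumption: the kinetic resolution follows the usual empirical rule for secondary allylic alcohols, under which D-(−)-diisopropyl tartrate consumes the S alcohol of this aryl vinyl carbinol.

Step 1
Reactants: 1 3,4-dimethoxybenzaldehyde; 2 vinylmagnesium bromide
Product: 3 rac-1-(3,4-dimethoxyphenyl)prop-2-en-1-ol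
Conditions: THF, 0 °C; aq NH4Cl
Reagents that add atoms: none
Why: 1,2-addition of a vinyl Grignard reagent to an aromatic aldehyde gives the racemic secondary allylic alcohol; C2 is formed without control here and is resolved in step 2.

Step 2
Reactants: 3 rac-1-(3,4-dimethoxyphenyl)prop-2-en-1-ol
Product: 4 (R)-1-(3,4-dimethoxyphenyl)prop-2-en-1-ol
Conditions: Ti(OiPr)4 (cat.), D-(−)-diisopropyl tartrate (cat.), tBuOOH (0.6 equiv), 4 Å molecular sieves, CH2Cl2, −20 °C
Reagents that add atoms: none
Why: Sharpless kinetic resolution; with the D-(−)-tartrate the titanium catalyst should epoxidise the S alcohol much faster than the R alcohol, so the unreacted alcohol is left as the R enantiomer and C2 of the target is set by the tartrate.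

Step 3
Reactants: 4 (R)-1-(3,4-dimethoxyphenyl)prop-2-en-1-ol; 5 vinyl-Bpin (2-ethenyl-4,4,5,5-tetramethyl-1,3,2-dioxaborolane)
Product: 6 (R,E)-1-(3,4-dimethoxyphenyl)-3-(Bpin)prop-2-en-1-ol
Conditions: second-generation Grubbs catalyst (cat.), 1,4-benzoquinone (cat.), CH2Cl2, 40 °C
Reagents that add atoms: none
Why: olefin cross-metathesis of a terminal allylic alcohol with vinyl-Bpin should give the E alkenylboronate, the benzoquinone suppresses ruthenium hydride isomerisation of the allylic alcohol, and C2 is not touched.

Step 4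
Reactants: 7 isovanillin (3-hydroxy-4-methoxybenzaldehyde); 8 (triphenylphosphoranylidene)acetaldehyde
Product: 9 (E)-3-(3-hydroxy-4-methoxyphenyl)prop-2-enal
Conditions: toluene, 80 °C
Reagents that add atoms: none
Why: Wittig reaction of the stabilised formyl ylide with the aromatic aldehyde should give the E enal, and the meta phenol does not deactivate the formyl group.

Step 5
Reactants: 6 (R,E)-1-(3,4-dimethoxyphenyl)-3-(Bpin)prop-2-en-1-ol; 9 (E)-3-(3-hydroxy-4-methoxyphenyl)prop-2-enal
Product: 11 Diels–Alder adduct (oxolane-bridged bicyclo[2.2.2]octenone boronate; C2 R), via masked ortho-benzoquinone 10 (not isolated)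
Conditions: PhI(OAc)2 (slow addition), NaHCO3, CH2Cl2 (dilute), 0 to 40 °C
Reagents that add atoms: none
Why: PhI(OAc)2 (trivalent iodine) binds the C7 phenol oxygen of 9 and, as iodobenzene leaves, the electron-poor ring is captured by the hydroxyl group of 6 at C7a, the ortho carbon whose own methoxy group best carries the positive charge, which makes the O1–C7a bond and gives the cyclohexa-2,4-dienone ketal 10. The diene C3a=C4–C5=C6 of 10 then adds the tethered alkene in an intramolecular Diels–Alder reaction that joins C3 to C3a and the boron-bearing carbon to C6; the closest known reaction type is the tandem oxidative acetalisation/intramolecular Diels–Alder reaction of 2-methoxyphenols with allylic alcohols. The five-membered ring O1–C2–C3–C3a–C7a closes over the three-atom tether C7a–O1–C2 of a type 1 intramolecular [4+2] cycloaddition, and the same suprafacial event closes the two six-membered rings of the bicyclo[2.2.2]octenone. C2 is not touched and stays R, while C7a, C3a, C3, C6 and the boron-bearing carbon are fixed relative to each other by the tether (the alkene can only reach the diene face that carries O1) and by the E alkene; their relation to C2 is not controlled, which is harmless because four of them are erased and C3 is reset in step 6. The step needs capture at C7a instead of the free para carbon C4, which the C7a methoxy group secures, bonding of C3 to C3a instead of C6, which the tether length secures, and cyclisation ahead of dimerisation of 10, which slow addition of the oxidant and dilution favour.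

Step 6
Reactants: 11 Diels–Alder adduct
Product: 13 (2R,3R)-2-(3,4-dimethoxyphenyl)-7-hydroxy-5-[(E)-3-oxoprop-1-enyl]-2,3-dihydrobenzofuran-3-carbaldehyde (trans), via beta-hydroxy ketone 12 (not isolated)
Conditions: Me3NO, THF, 60 °C; then MeOH, DBU (cat.), 0 °C to rt
Reagents that add atoms: trimethylamine N-oxide, C[N+](C)(C)[O-]
Why: the amine oxide turns the C–B bond into C–O (1,2-shift from boron to oxygen), methanolysis frees beta-hydroxy ketone 12, which cannot dehydrate (bridgehead) and therefore undergoes base-induced retro-aldol cleavage of the C6–CH(OH) bond, E1cB loss of the C7a methoxy group (not of O1, which the oxolane holds near the ring plane and out of overlap) restores aromatic ring A, and the formyl-bearing C3 equilibrates through its enolate to the trans isomer under control of the C2 aryl group.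

Step 7
Reactants: 13 trans phenol dialdehyde
Product: 14 (E)-3-[(2R,3S)-2-(3,4-dimethoxyphenyl)-7-hydroxy-3-(hydroxymethyl)-2,3-dihydrobenzofuran-5-yl]prop-2-enal
Conditions: NaBH4, MeOH/CH2Cl2 (1:1), −78 °C
Reagents that add atoms: none
Why: chemoselective borohydride reduction; at low temperature the saturated aldehyde on C3 is far more electrophilic than the aryl-conjugated enal, so only it should be reduced, and the cold, short contact avoids epimerisation at C3.

Step 8
Reactants: 14 phenol hydroxy enal
Product: 15 4-O-methylbalanophonin, (E)-3-[(2R,3S)-2-(3,4-dimethoxyphenyl)-3-(hydroxymethyl)-7-methoxy-2,3-dihydrobenzofuran-5-yl]prop-2-enal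
Conditions: MeI, K2CO3, acetone, rt
Reagents that add atoms: iodomethane, CI
Why: Williamson ether synthesis; only the acidic C7 phenol is deprotonated by K2CO3, so methylation should occur there and not at the primary alcohol, and no stereocentre carries an acidic hydrogen any more.

Compound list
1 | 3,4-dimethoxybenzaldehyde | COc1ccc(C=O)cc1OC | starting material
2 | vinylmagnesium bromide | C=C[Mg]Br | starting material
3 | rac-1-(3,4-dimethoxyphenyl)prop-2-en-1-ol | COc1ccc(C(O)C=C)cc1OC | intermediate
4 | (R)-1-(3,4-dimethoxyphenyl)prop-2-en-1-ol | COc1ccc([C@@H](C=C)O)cc1OC | intermediate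
5 | 2-ethenyl-4,4,5,5-tetramethyl-1,3,2-dioxaborolane (vinyl-Bpin) | C=CB1OC(C)(C)C(C)(C)O1 | starting material
6 | (R,E)-1-(3,4-dimethoxyphenyl)-3-(4,4,5,5-tetramethyl-1,3,2-dioxaborolan-2-yl)prop-2-en-1-ol | COc1ccc([C@@H](/C=C/B2OC(C)(C)C(C)(C)O2)O)cc1OC | intermediate
7 | isovanillin (3-hydroxy-4-methoxybenzaldehyde) | COc1ccc(C=O)cc1O | starting material
8 | (triphenylphosphoranylidene)acetaldehyde | O=CC=P(c1ccccc1)(c1ccccc1)c1ccccc1 | starting material
9 | (E)-3-(3-hydroxy-4-methoxyphenyl)prop-2-enal | COc1ccc(/C=C/C=O)cc1O | intermediate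
10 | masked ortho-benzoquinone: 6-methoxy-6-{[(R,E)-1-(3,4-dimethoxyphenyl)-3-(Bpin)prop-2-enyl]oxy}-3-[(E)-3-oxoprop-1-enyl]cyclohexa-2,4-dien-1-one, both epimers at the ketal carbon C7a | COC1(O[C@@H](c2ccc(OC)c(OC)c2)/C=C/B2OC(C)(C)C(C)(C)O2)C=CC(/C=C/C=O)=CC1=O | intermediate
11 | Diels–Alder adduct: bicyclo[2.2.2]octenone with C7 as ketone, C7a as ketal carbon (OMe and O1), new bonds C3–C3a and CH(Bpin)–C6, alkene C4=C5 bearing the (E)-3-oxoprop-1-enyl chain on C5, oxolane ring O1–C2–C3–C3a–C7a; C2 R, the ring centres as two diastereomers | O=C1C2C(B3OC(C)(C)C(C)(C)O3)C4[C@H](c5ccc(OC)c(OC)c5)OC1(OC)C4C=C2/C=C/C=O | intermediate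
12 | beta-hydroxy ketone: adduct 11 with OH in place of Bpin | O=C1C2C(O)C4[C@H](c5ccc(OC)c(OC)c5)OC1(OC)C4C=C2/C=C/C=O | intermediate
13 | (2R,3R)-2-(3,4-dimethoxyphenyl)-7-hydroxy-5-[(E)-3-oxoprop-1-enyl]-2,3-dihydrobenzofuran-3-carbaldehyde | COc1ccc([C@@H]2Oc3c(O)cc(/C=C/C=O)cc3[C@H]2C=O)cc1OC | intermediate
14 | (E)-3-[(2R,3S)-2-(3,4-dimethoxyphenyl)-7-hydroxy-3-(hydroxymethyl)-2,3-dihydrobenzofuran-5-yl]prop-2-enal | COc1ccc([C@@H]2Oc3c(O)cc(/C=C/C=O)cc3[C@H]2CO)cc1OC | intermediate
15 | 4-O-methylbalanophonin | COc1ccc([C@@H]2Oc3c(OC)cc(/C=C/C=O)cc3[C@H]2CO)cc1OC | target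

Total step count: 8. Longest linear sequence: 7 (steps 1, 2, 3, 5, 6, 7, 8).

Steps most likely to fail

Step 5. Capture of the oxidised phenol by the hindered secondary alcohol may lose out to capture by acetate and to Diels–Alder dimerisation of the dienone. One of the two ketal epimers may also cyclise slowly. The fallback sets out from 6, comes back at 15 and makes the two bonds in two separate operations.
- 5-Bromovanillin is converted through its aryl fluorosulfonate (SO2F2, NMe4F) into 3-bromo-4-fluoro-5-methoxybenzaldehyde F1.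
- The sodium alkoxide of 6 (NaH, DMF) displaces the fluoride para to the formyl group by nucleophilic aromatic substitution to give the aryl ether F2.
- Bu3SnH/AIBN turns the C–Br bond into an aryl radical that closes 5-exo-trig on C3, trans to the C2 aryl group, through an alpha-boryl radical to give the boronate F3.
- Me3NO gives the hydroxy aldehyde F4, and a Wittig reaction with 8 gives 15.

Step 6. The retro-aldol cleavage may stall. The beta-aryloxy aldehyde formed may open by E1cB loss of O1 or condense with the enal under base before it is isolated. The fallback sets out from 12 (isolated after aqueous work-up of the Me3NO oxidation), comes back at 15 and replaces the retro-aldol by a retro-Claisen cleavage that delivers a more robust ester.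
- Dess–Martin periodinane gives the non-enolisable beta-diketone F5.
- K2CO3/MeOH adds methoxide to the less hindered new ketone, cleaves its bond to C6 and aromatises to the trans phenol methyl ester F6.
- MeI/K2CO3 gives the methyl ether F7.
- iBu2AlH reduces the ester and the enal to the diol F8.
- MnO2 re-oxidises only the cinnamyl alcohol to give 15.

Step 7. Hydride may also attack the enal, so that over-reduction erodes the chemoselectivity. The fallback sets out from 13 and comes back at 14. A Luche reduction (NaBH4, CeCl3·7H2O, MeOH) takes both aldehydes to the phenol diol F9, and MnO2 then oxidises only the allylic (cinnamyl) alcohol.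

Further compounds
F1 | step 5 | 3-bromo-4-fluoro-5-methoxybenzaldehyde | COc1cc(C=O)cc(Br)c1F
F2 | step 5 | 3-bromo-4-{[(R,E)-1-(3,4-dimethoxyphenyl)-3-(Bpin)prop-2-enyl]oxy}-5-methoxybenzaldehyde | COc1ccc([C@@H](/C=C/B2OC(C)(C)C(C)(C)O2)Oc2c(Br)cc(C=O)cc2OC)cc1OC
F3 | step 5 | trans-(2R,3R)-2-(3,4-dimethoxyphenyl)-7-methoxy-3-[(Bpin)methyl]-2,3-dihydrobenzofuran-5-carbaldehyde | COc1ccc([C@@H]2Oc3c(OC)cc(C=O)cc3[C@H]2CB4OC(C)(C)C(C)(C)O4)cc1OC
F4 | step 5 | (2R,3S)-2-(3,4-dimethoxyphenyl)-3-(hydroxymethyl)-7-methoxy-2,3-dihydrobenzofuran-5-carbaldehyde | COc1ccc([C@@H]2Oc3c(OC)cc(C=O)cc3[C@H]2CO)cc1OC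
F5 | step 6 | beta-diketone: compound 12 with the carbinol oxidised to a ketone | O=C1C2C(=O)C4[C@H](c5ccc(OC)c(OC)c5)OC1(OC)C4C=C2/C=C/C=O
F6 | step 6 | methyl trans-(2R,3R)-2-(3,4-dimethoxyphenyl)-7-hydroxy-5-[(E)-3-oxoprop-1-enyl]-2,3-dihydrobenzofuran-3-carboxylate | COc1ccc([C@@H]2Oc3c(O)cc(/C=C/C=O)cc3[C@H]2C(=O)OC)cc1OC
F7 | step 6 | methyl trans-(2R,3R)-2-(3,4-dimethoxyphenyl)-7-methoxy-5-[(E)-3-oxoprop-1-enyl]-2,3-dihydrobenzofuran-3-carboxylate | COc1ccc([C@@H]2Oc3c(OC)cc(/C=C/C=O)cc3[C@H]2C(=O)OC)cc1OC
F8 | step 6 | (E)-3-[(2R,3S)-2-(3,4-dimethoxyphenyl)-3-(hydroxymethyl)-7-methoxy-2,3-dihydrobenzofuran-5-yl]prop-2-en-1-ol | COc1ccc([C@@H]2Oc3c(OC)cc(/C=C/CO)cc3[C@H]2CO)cc1OC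
F9 | step 7 | (2R,3S)-2-(3,4-dimethoxyphenyl)-3-(hydroxymethyl)-5-[(E)-3-hydroxyprop-1-enyl]-2,3-dihydrobenzofuran-7-ol | COc1ccc([C@@H]2Oc3c(O)cc(/C=C/CO)cc3[C@H]2CO)cc1OC
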